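Ring B is disconnected at C5–C6 and C8–C9. This exposes two electrophilic carbons on ring A, the ketone carbon C5 and an aldehyde carbon C9, held 1,3 across quaternary C10, and a four-carbon unit C6–C7–C8(–C12). In the key step a doubly deprotonated β-keto phosphonate joins C8 to C9 by aldol addition and C6 to C5 by intramolecular Horner–Wadsworth–Emmons olefination, closing ring B in one flask. The temporary C7 oxygen then controls H-5, the α-oriented benzyl group at C9 and the position of the C7=C8 double bond. The precursor is a monocyclic keto aldehyde, (R)-1,3,3-trimethyl-2-oxocyclohexanecarbaldehyde.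

Key step: step 5

Remark: the target is carried through and drawn as the free hydrogen sulfate (in practice it would be stored as its sodium salt); the two hydroxyl groups meta to the side chain of the tetraol are equivalent, so sulfation of either gives the same compound. Atom numbers C1–C12 are drimane numbers.

Step 1
Reactants: 1 2,2,6-trimethylcyclohexanone; 2 allyl chloroformate
Product: 3 allyl 2,6,6-trimethylcyclohex-1-en-1-yl carbonate
Conditions: LiN(SiMe3)2, THF, 0 °C; then 2, -78 °C to 25 °C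
Reagents that add atoms: allyl chloroformate C=CCOC(=O)Cl
Why: The ketone has a single enolisable position and its hindered tetrasubstituted lithium enolate should be acylated on oxygen (enol carbonate formation).

Step 2
Reactants: 3 allyl 2,6,6-trimethylcyclohex-1-en-1-yl carbonate
Product: 4 (R)-2-allyl-2,6,6-trimethylcyclohexanone
Conditions: Pd2(dba)3 (zerovalent palladium, 2.5 mol %), (R)-t-Bu-PHOX [(R)-4-tert-butyl-2-(2-diphenylphosphanylphenyl)-4,5-dihydrooxazole], THF, 25 °C
Reagents that add atoms: none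
Why: Decarboxylative asymmetric allylic alkylation (enantioselective Tsuji allylation) gives an allylpalladium enolate that recombines at carbon, and the ligand enantiomer is chosen so that the quaternary centre (future C10) is formed as R.

Step 3
Reactants: 4 (R)-2-allyl-2,6,6-trimethylcyclohexanone
Product: 5 (R)-2,2,6-trimethyl-6-[(1E)-prop-1-en-1-yl]cyclohexanone
Conditions: PdCl2(MeCN)2 (divalent palladium, 5 mol %), benzene, 70 °C
Reagents that add atoms: none
Why: Metal hydride mediated alkene isomerisation should move the terminal double bond one position to the more substituted E-propenyl isomer, and the quaternary carbon stops further migration.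

Step 4
Reactants: 5 (R)-2,2,6-trimethyl-6-[(1E)-prop-1-en-1-yl]cyclohexanone
Product: 6 (R)-1,3,3-trimethyl-2-oxocyclohexane-1-carbaldehyde
Conditions: O3, CH2Cl2/MeOH, -78 °C; then Me2S, -78 °C to 25 °C
Reagents that add atoms: ozone [O-][O+]=O
Why: Ozonolysis with reductive work-up cleaves the only alkene, and the aldehyde cannot enolise, so the quaternary stereocentre is untouched.

Step 5
Reactants: 6 (R)-1,3,3-trimethyl-2-oxocyclohexane-1-carbaldehyde; 7 diethyl (2-oxobutyl)phosphonate
Product: 9 (4aS)-4-hydroxy-3,4a,8,8-tetramethyl-4,4a,5,6,7,8-hexahydronaphthalen-2(3H)-one, via aldol adduct 8 (not isolated)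
Conditions: 7, NaH, THF, 0 °C; n-BuLi, 0 °C; then 6, -78 °C; then 25 °C to 50 °C; aqueous NH4Cl
Reagents that add atoms: diethyl (2-oxobutyl)phosphonate CCC(=O)CP(=O)(OCC)OCC
Why: Doubly deprotonated 7 reacts first at its more basic γ-carbon (C8, which carries the future C12 methyl) with the aldehyde carbon C9 of 6 (aldol addition), and on warming the remaining phosphonate-stabilised carbanion (C6) adds to the ring-A ketone C5 and expels diethyl phosphate (intramolecular Horner–Wadsworth–Emmons olefination), so C8–C9 and C5=C6 are made in one flask. The closest known reaction types are the γ-aldol and γ-alkylation chemistry of β-keto phosphonate dianions and the intramolecular Horner–Wadsworth–Emmons cyclohexenone annulation, which together amount to a [3+3] annulation of the C6–C7–C8 unit onto the C5/C10/C9 keto aldehyde. Ring B closes in the olefination step by 6-exo-trig addition of the carbanion to the ketone carbonyl followed by syn elimination of phosphate. No stereocentre made here has to be controlled, because C8 and C9 form as a mixture that is erased in step 6 and C10 cannot epimerise since neither carbonyl of 6 is enolisable. The step needs site selectivity (γ-carbon before α-carbon, aldehyde before ketone), which the reactivity order of the dianion and the much higher electrophilicity of the aldehyde over the doubly neopentyl ketone should secure. It also needs ring closure to outrun retro-aldol cleavage of the aldolate, which is why the addition is run at -78 °C and the mixture is warmed only for the intramolecular olefination.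

Step 6
Reactants: 9 (4aS)-4-hydroxy-3,4a,8,8-tetramethyl-4,4a,5,6,7,8-hexahydronaphthalen-2(3H)-one
Product: 11 (4aR,8aS)-3,4a,8,8-tetramethyl-4a,5,6,7,8,8a-hexahydronaphthalen-2(1H)-one, via hydroxy ketone 10 (not isolated)
Conditions: Li, NH3(l)/THF, -78 °C; NH4Cl; then TsOH·H2O (cat.), benzene, 80 °C
Reagents that add atoms: none
Why: Dissolving-metal (Birch-type) reduction of the C5=C6 enone should protonate C5 on the face opposite the C10 methyl (trans ring fusion), the C9 alkoxide arm stays inert because the enolate lies on the C6 side, and acid-catalysed dehydration of the β-hydroxy ketone then gives the conjugated C8=C9 enone.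

Step 7
Reactants: 12 1,2,4,5-tetramethoxybenzene
Product: 13 (2,3,5,6-tetramethoxyphenyl)methanol
Conditions: n-BuLi, TMEDA, THF, 0 °C; then paraformaldehyde, 0 °C to 25 °C
Reagents that add atoms: formaldehyde (as paraformaldehyde) C=O
Why: Directed ortho-lithiation between two methoxy groups (both ring hydrogens are equivalent) followed by hydroxymethylation.

Step 8
Reactants: 13 (2,3,5,6-tetramethoxyphenyl)methanol
Product: 14 3-(chloromethyl)-1,2,4,5-tetramethoxybenzene
Conditions: SOCl2, CH2Cl2, 0 °C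
Reagents that add atoms: thionyl chloride O=S(Cl)Cl
Why: Chlorodehydroxylation of an electron-rich benzylic alcohol through its chlorosulfite.

Step 9
Reactants: 11 (4aR,8aS)-3,4a,8,8-tetramethyl-4a,5,6,7,8,8a-hexahydronaphthalen-2(1H)-one; 14 3-(chloromethyl)-1,2,4,5-tetramethoxybenzene
Product: 17 (1S,4aS,8aS)-2,5,5,8a-tetramethyl-1-[(2,3,5,6-tetramethoxyphenyl)methyl]-1,4,4a,5,6,7,8,8a-octahydronaphthalen-3-yl trifluoromethanesulfonate, via (2,3,5,6-tetramethoxybenzyl)magnesium chloride 15 (not isolated), via chloromagnesium enolate 16 (not isolated)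
Conditions: 14, Mg, THF, 0 °C (slow addition); CuBr·SMe2 (20 mol %), DMPU, -40 °C, then 11; then PhNTf2, -40 °C to 25 °C
Reagents that add atoms: 3-(chloromethyl)-1,2,4,5-tetramethoxybenzene COc1cc(OC)c(OC)c(CCl)c1OC; N-phenylbis(trifluoromethanesulfonimide) O=S(=O)(N(c1ccccc1)S(=O)(=O)C(F)(F)F)C(F)(F)F
Why: Copper-catalysed conjugate addition of the benzylic Grignard reagent should occur axially at C9 on the face opposite the axial C10 methyl (benzyl group α, trans to that methyl), and the regiodefined C7=C8 enolate is trapped on oxygen (enolate O-triflation).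

Step 10
Reactants: 17 (1S,4aS,8aS)-2,5,5,8a-tetramethyl-1-[(2,3,5,6-tetramethoxyphenyl)methyl]-1,4,4a,5,6,7,8,8a-octahydronaphthalen-3-yl trifluoromethanesulfonate
Product: 18 3-{[(1R,4aS,8aS)-2,5,5,8a-tetramethyl-1,4,4a,5,6,7,8,8a-octahydronaphthalen-1-yl]methyl}-1,2,4,5-tetramethoxybenzene
Conditions: Pd(OAc)2 (5 mol %), PPh3, n-Bu3N, HCO2H, DMF, 60 °C
Reagents that add atoms: none
Why: Palladium-catalysed formate reduction of the enol triflate (oxidative addition, formate exchange, decarboxylation, C–H reductive elimination) replaces the triflate by hydrogen without moving the C7=C8 double bond.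

Step 11
Reactants: 18 3-{[(1R,4aS,8aS)-2,5,5,8a-tetramethyl-1,4,4a,5,6,7,8,8a-octahydronaphthalen-1-yl]methyl}-1,2,4,5-tetramethoxybenzene
Product: 19 2,5-dimethoxy-3-{[(1R,4aS,8aS)-2,5,5,8a-tetramethyl-1,4,4a,5,6,7,8,8a-octahydronaphthalen-1-yl]methyl}cyclohexa-2,5-diene-1,4-dione
Conditions: (NH4)2Ce(NO3)6, MeCN/H2O, 0 °C
Reagents that add atoms: water O
Why: Oxidative demethylation of a para-dimethoxy pair gives the para-quinone, and because the two para pairs of the aryl group are equivalent only one 2,5-dimethoxyquinone should form.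

Step 12
Reactants: 19 2,5-dimethoxy-3-{[(1R,4aS,8aS)-2,5,5,8a-tetramethyl-1,4,4a,5,6,7,8,8a-octahydronaphthalen-1-yl]methyl}cyclohexa-2,5-diene-1,4-dione
Product: 20 2,5-dihydroxy-3-{[(1R,4aS,8aS)-2,5,5,8a-tetramethyl-1,4,4a,5,6,7,8,8a-octahydronaphthalen-1-yl]methyl}cyclohexa-2,5-diene-1,4-dione
Conditions: NaOH, EtOH/H2O, 60 °C (argon); then HCl (aq.), 0 °C
Reagents that add atoms: water O
Why: Both methoxy groups are vinylogous esters and should be replaced by hydroxide through addition–elimination (vinylogous ester hydrolysis).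

Step 13
Reactants: 20 2,5-dihydroxy-3-{[(1R,4aS,8aS)-2,5,5,8a-tetramethyl-1,4,4a,5,6,7,8,8a-octahydronaphthalen-1-yl]methyl}cyclohexa-2,5-diene-1,4-dione
Product: 22 2,4,5-trihydroxy-3-{[(1R,4aS,8aS)-2,5,5,8a-tetramethyl-1,4,4a,5,6,7,8,8a-octahydronaphthalen-1-yl]methyl}phenyl hydrogen sulfate, via tetraol 21 (not isolated)
Conditions: Na2S2O4, EtOAc/H2O, 25 °C (argon); then SO3·pyridine (1.0 equiv), pyridine, 0 °C; H+ ion-exchange resin, 0 °C
Reagents that add atoms: sulfur trioxide pyridine complex [O-]S(=O)(=O)[n+]1ccccc1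
Why: Dithionite reduces the quinone to the tetraol, whose two equivalent hydroxyls meta to the side chain are the least hindered, so one equivalent of the SO3 complex should sulfate one of them while the two hydroxyls flanking the bulky side chain react more slowly (phenol O-sulfation).

Compound list
1 | 2,2,6-trimethylcyclohexanone (racemic) | CC1CCCC(C)(C)C1=O | starting material
2 | allyl chloroformate | C=CCOC(=O)Cl | starting material
3 | allyl 2,6,6-trimethylcyclohex-1-en-1-yl carbonate | C=CCOC(=O)OC1=C(C)CCCC1(C)C | intermediate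
4 | (R)-2-allyl-2,6,6-trimethylcyclohexanone | O=C1C(C)(C)CCC[C@]1(C)CC=C | intermediate
5 | (R)-2,2,6-trimethyl-6-[(1E)-prop-1-en-1-yl]cyclohexanone | O=C1C(C)(C)CCC[C@]1(C)/C=C/C | intermediate
6 | (R)-1,3,3-trimethyl-2-oxocyclohexane-1-carbaldehyde | O=C[C@@]1(C)CCCC(C)(C)C1=O | intermediate
7 | diethyl (2-oxobutyl)phosphonate | CCC(=O)CP(=O)(OCC)OCC | starting material
8 | diethyl {4-hydroxy-3-methyl-2-oxo-4-[(1R)-1,3,3-trimethyl-2-oxocyclohexyl]butyl}phosphonate (aldol adduct, mixture at the two new centres) | CCOP(=O)(OCC)CC(=O)C(C)C(O)[C@@]1(C)CCCC(C)(C)C1=O | intermediate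
9 | (4aS)-4-hydroxy-3,4a,8,8-tetramethyl-4,4a,5,6,7,8-hexahydronaphthalen-2(3H)-one (mixture at C3 and C4) | CC1C(=O)C=C2C(C)(C)CCC[C@]2(C)C1O | intermediate
10 | (4aS,8aS)-4-hydroxy-3,4a,8,8-tetramethyloctahydronaphthalen-2(1H)-one (trans-fused, mixture at C3 and C4) | CC1C(=O)C[C@H]2C(C)(C)CCC[C@]2(C)C1O | intermediate
11 | (4aR,8aS)-3,4a,8,8-tetramethyl-4a,5,6,7,8,8a-hexahydronaphthalen-2(1H)-one (trans-fused; 11-nor-drim-8-en-7-one) | O=C1C[C@H]2C(C)(C)CCC[C@]2(C)C=C1C | intermediate
12 | 1,2,4,5-tetramethoxybenzene | COc1cc(OC)c(OC)cc1OC | starting material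
13 | (2,3,5,6-tetramethoxyphenyl)methanol | COc1cc(OC)c(OC)c(CO)c1OC | intermediate
14 | 3-(chloromethyl)-1,2,4,5-tetramethoxybenzene | COc1cc(OC)c(OC)c(CCl)c1OC | intermediate
15 | (2,3,5,6-tetramethoxybenzyl)magnesium chloride | COc1cc(OC)c(OC)c(C[Mg]Cl)c1OC | intermediate
16 | chloromagnesium enolate of the 9α-benzylated 7-ketone (C7=C8 enolate; 5α-H, 9β-H, 10β-methyl) | CC1=C(O[Mg]Cl)C[C@H]2C(C)(C)CCC[C@]2(C)[C@@H]1Cc1c(OC)c(OC)cc(OC)c1OC | intermediate
17 | (1S,4aS,8aS)-2,5,5,8a-tetramethyl-1-[(2,3,5,6-tetramethoxyphenyl)methyl]-1,4,4a,5,6,7,8,8a-octahydronaphthalen-3-yl trifluoromethanesulfonate | CC1=C(OS(=O)(=O)C(F)(F)F)C[C@H]2C(C)(C)CCC[C@]2(C)[C@@H]1Cc1c(OC)c(OC)cc(OC)c1OC | intermediate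
18 | 3-{[(1R,4aS,8aS)-2,5,5,8a-tetramethyl-1,4,4a,5,6,7,8,8a-octahydronaphthalen-1-yl]methyl}-1,2,4,5-tetramethoxybenzene | CC1=CC[C@H]2C(C)(C)CCC[C@]2(C)[C@@H]1Cc1c(OC)c(OC)cc(OC)c1OC | intermediate
19 | 2,5-dimethoxy-3-{[(1R,4aS,8aS)-2,5,5,8a-tetramethyl-1,4,4a,5,6,7,8,8a-octahydronaphthalen-1-yl]methyl}cyclohexa-2,5-diene-1,4-dione | CC1=CC[C@H]2C(C)(C)CCC[C@]2(C)[C@@H]1CC1=C(OC)C(=O)C=C(OC)C1=O | intermediate
20 | 2,5-dihydroxy-3-{[(1R,4aS,8aS)-2,5,5,8a-tetramethyl-1,4,4a,5,6,7,8,8a-octahydronaphthalen-1-yl]methyl}cyclohexa-2,5-diene-1,4-dione | CC1=CC[C@H]2C(C)(C)CCC[C@]2(C)[C@@H]1CC1=C(O)C(=O)C=C(O)C1=O | intermediate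
21 | 3-{[(1R,4aS,8aS)-2,5,5,8a-tetramethyl-1,4,4a,5,6,7,8,8a-octahydronaphthalen-1-yl]methyl}benzene-1,2,4,5-tetrol | CC1=CC[C@H]2C(C)(C)CCC[C@]2(C)[C@@H]1Cc1c(O)c(O)cc(O)c1O | intermediate
22 | 2,4,5-trihydroxy-3-{[(1R,4aS,8aS)-2,5,5,8a-tetramethyl-1,4,4a,5,6,7,8,8a-octahydronaphthalen-1-yl]methyl}phenyl hydrogen sulfate | CC1=CC[C@H]2C(C)(C)CCC[C@]2(C)[C@@H]1Cc1c(O)c(O)cc(OS(=O)(=O)O)c1O | target

Total step count: 13 (11 in the main line, 2 for the benzylic chloride 14).
Longest linear sequence: 11 steps (steps 1–6 and 9–13).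

Steps most likely to fail

Step 5. The aldolate may fragment by retro-aldol loss of the formyl carbon before the ring closes, or the olefination may stall at the doubly neopentyl ketone. The fallback sets out from 6 and makes C8=C9 first, so that no basic aldolate persists. Horner–Wadsworth–Emmons reaction of 6 with dimethyl (3-oxobutan-2-yl)phosphonate (Ba(OH)2, wet THF) should give (R)-2,2,6-trimethyl-6-[(1E)-2-methyl-3-oxobut-1-en-1-yl]cyclohexanone F1. KOH in xylenes at 110 °C with removal of water (E/Z equilibration by reversible conjugate addition, then aldol condensation of the methyl ketone onto C5) should close the cross-conjugated dienone (4aR)-3,4a,8,8-tetramethyl-5,6,7,8-tetrahydronaphthalen-2(4aH)-one F2. Copper-catalysed addition of the Grignard reagent 15 should go to C9, the only β-carbon that carries hydrogen, anti to the angular methyl, and aqueous work-up gives the 9α-benzylated Δ5-7-ketone F3. Li/NH3 then sets H-5 trans and gives the saturated 9α-benzylated 7-ketone F4. Triflation of its equilibrated, more substituted C7=C8 potassium enolate (KH, THF, 25 °C; PhNTf2) comes back to the route at 17.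

Step 9. Transfer of the hindered benzylic group to the neopentyl β-carbon may be poor, with homocoupling of the Grignard reagent or 1,2-addition taking over. The fallback sets out from 11 and builds C9–C11 with a small vinyl nucleophile, attaching the arene afterwards. Vinylmagnesium bromide with CuBr·SMe2, then PhNTf2, should give the 9α-vinyl enol triflate F5, and Pd(OAc)2/PPh3/HCO2H/n-Bu3N should reduce it to the 9α-vinyl diene F6. OsO4 (cat.)/NaIO4 with 2,6-lutidine cleaves the monosubstituted alkene in preference to the hindered ring alkene and should give the 9α-aldehyde F7, which is used cold and at once to avoid epimerisation at C9. Addition of 2,3,5,6-tetramethoxyphenyllithium F8 (from 12 and n-BuLi) at -78 °C gives the benzylic alcohol F9, and ionic hydrogenation (Et3SiH, CF3CO2H, CH2Cl2, -20 °C) removes the benzylic hydroxyl and comes back to the route at 18.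

Step 13. The tetraol may be sulfated twice or at a hindered hydroxyl, and it is prone to air oxidation. The fallback sets out from 20 and frees only one unhindered hydroxyl. Allyl bromide and K2CO3 in DMF should give the 2,5-bis(allyloxy)quinone F10. Na2S2O4 reduces it to the bis(allyloxy)hydroquinone F11 (not isolated), whose hydroxyl next to the ring hydrogen is far more accessible than the one next to the side chain. SO3·pyridine then gives the monosulfate F12, and Pd(PPh3)4 (zerovalent palladium) with morpholine removes both allyl groups and comes back to the route at 22.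

Further compounds
F1 | step 5 | (R)-2,2,6-trimethyl-6-[(1E)-2-methyl-3-oxobut-1-en-1-yl]cyclohexanone | CC(=O)/C(C)=C/[C@@]1(C)CCCC(C)(C)C1=O
F2 | step 5 | (4aR)-3,4a,8,8-tetramethyl-5,6,7,8-tetrahydronaphthalen-2(4aH)-one | CC1=C[C@@]2(C)CCCC(C)(C)C2=CC1=O
F3 | step 5 | 3,4a,8,8-tetramethyl-4-[(2,3,5,6-tetramethoxyphenyl)methyl]-4,4a,5,6,7,8-hexahydronaphthalen-2(3H)-one (benzyl group trans to the 4a-methyl, mixture at C3) | CC1C(=O)C=C2C(C)(C)CCC[C@]2(C)[C@@H]1Cc1c(OC)c(OC)cc(OC)c1OC
F4 | step 5 | 3,4a,8,8-tetramethyl-4-[(2,3,5,6-tetramethoxyphenyl)methyl]octahydronaphthalen-2(1H)-one (trans-fused, benzyl group trans to the 4a-methyl, mixture at C3) | CC1C(=O)C[C@H]2C(C)(C)CCC[C@]2(C)[C@@H]1Cc1c(OC)c(OC)cc(OC)c1OC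
F5 | step 9 | 9α-vinyl enol triflate (2,5,5,8a-tetramethyl-1-vinyl-1,4,4a,5,6,7,8,8a-octahydronaphthalen-3-yl trifluoromethanesulfonate, trans-fused, vinyl trans to the 8a-methyl) | CC1=C(OS(=O)(=O)C(F)(F)F)C[C@H]2C(C)(C)CCC[C@]2(C)[C@@H]1C=C
F6 | step 9 | 9α-vinyl diene (2,5,5,8a-tetramethyl-1-vinyl-1,4,4a,5,6,7,8,8a-octahydronaphthalene, trans-fused, vinyl trans to the 8a-methyl) | CC1=CC[C@H]2C(C)(C)CCC[C@]2(C)[C@@H]1C=C
F7 | step 9 | 9α-aldehyde (2,5,5,8a-tetramethyl-1,4,4a,5,6,7,8,8a-octahydronaphthalene-1-carbaldehyde, trans-fused, formyl trans to the 8a-methyl) | CC1=CC[C@H]2C(C)(C)CCC[C@]2(C)[C@@H]1C=O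
F8 | step 9 | 2,3,5,6-tetramethoxyphenyllithium | [Li]c1c(OC)c(OC)cc(OC)c1OC
F9 | step 9 | benzylic alcohol ((2,3,5,6-tetramethoxyphenyl)[2,5,5,8a-tetramethyl-1,4,4a,5,6,7,8,8a-octahydronaphthalen-1-yl]methanol, mixture at the carbinol carbon) | CC1=CC[C@H]2C(C)(C)CCC[C@]2(C)[C@@H]1C(O)c1c(OC)c(OC)cc(OC)c1OC
F10 | step 13 | 2,5-bis(allyloxy)-3-{[(1R,4aS,8aS)-2,5,5,8a-tetramethyl-1,4,4a,5,6,7,8,8a-octahydronaphthalen-1-yl]methyl}cyclohexa-2,5-diene-1,4-dione | CC1=CC[C@H]2C(C)(C)CCC[C@]2(C)[C@@H]1CC1=C(OCC=C)C(=O)C=C(OCC=C)C1=O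
F11 | step 13 | 2,5-bis(allyloxy)-3-{[(1R,4aS,8aS)-2,5,5,8a-tetramethyl-1,4,4a,5,6,7,8,8a-octahydronaphthalen-1-yl]methyl}benzene-1,4-diol | CC1=CC[C@H]2C(C)(C)CCC[C@]2(C)[C@@H]1Cc1c(O)c(OCC=C)cc(O)c1OCC=C
F12 | step 13 | 2,5-bis(allyloxy)-4-hydroxy-3-{[(1R,4aS,8aS)-2,5,5,8a-tetramethyl-1,4,4a,5,6,7,8,8a-octahydronaphthalen-1-yl]methyl}phenyl hydrogen sulfate | CC1=CC[C@H]2C(C)(C)CCC[C@]2(C)[C@@H]1Cc1c(O)c(OCC=C)cc(OS(=O)(=O)O)c1OCC=C
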